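**Retrosynthetic overview**

1. The route rests on the exocyclic C4=C11 methylene of ring A beside the quaternary ring-fusion carbon C5. It is the 1,3-transposed form of a C3=C4 alkene carrying C11–O, the cyclohexene that a C2=C3–C4=C5 diene leaves after adding across C5–C10.
2. End game: the C2′ phenol is freed from its MOM ether and sulfated before fluoride removes the two TIPS groups. The methylene comes from C11–OH by Mitsunobu/allylic diazene rearrangement, after reductive loss of the C1 sulfone.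
3. Rings A and B are closed together (the aromatic ring is bought in) by one intramolecular Diels–Alder reaction of an (E)-vinyl sulfone (C1=C10) with the tethered diene, forming C1–C2 and C5–C10.
4. The triene comes from Horner–Wadsworth–Emmons olefination at the C10 aldehyde and a B-alkyl Suzuki coupling (C5–C6) with a dienyl iodide made from but-2-yn-1-ol by anti-carbomagnesiation.
5. C8 is bought as (R)-4-methyloxolan-2-one; C9 is set by two enolate alkylations anti to the C8 methyl (MeI, then the benzylic bromide from 5-bromovanillin). The lactone carbonyl is then transposed to give the C7=C6 vinyl group.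

Key step: step 18

Numbering and abbreviation: decalin atoms C1–C10 as in the target (C4 carries the exocyclic carbon C11, C5 the angular methyl, C9 the quaternary carbon, C10 the ring-fusion hydrogen). Ar = 2-(methoxymethoxy)-3-(triisopropylsilyloxy)-5-[(triisopropylsilyloxy)methyl]phenyl.

Assumption: the target is taken in the neutral hydrogen sulfate form drawn (released from its sodium salt in the last step; it would be stored as a salt), and (R)-4-methyloxolan-2-one is taken as a purchasable chiral building block.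

**Route**

Step 1
Reactants: 1 5-bromovanillin
Product: 2 3-bromo-4,5-dihydroxybenzaldehyde
Conditions: AlCl3, pyridine, CH2Cl2, reflux; then aq HCl
Reagents that add atoms: none
Why: Lewis-acid-assisted aryl methyl ether cleavage, in which AlCl3 chelates the ortho hydroxy/methoxy pair and pyridine removes the methyl group by SN2, leaving the aldehyde and the bromide untouched.

Step 2
Reactants: 2 3-bromo-4,5-dihydroxybenzaldehyde
Product: 3 3-bromo-5-hydroxy-4-(methoxymethoxy)benzaldehyde
Conditions: MOMCl (1.0 equiv), K2CO3 (1.0 equiv), acetone, 0 °C → rt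
Reagents that add atoms: chloromethyl methyl ether, COCCl
Why: Regioselective Williamson-type O-alkylation, since one equivalent of base should ionise only the far more acidic 4-OH (para to the formyl group, ortho to bromine) and the small MOMCl alkylates that phenoxide.

Step 3
Reactants: 3 3-bromo-5-hydroxy-4-(methoxymethoxy)benzaldehyde
Product: 4 3-bromo-5-(hydroxymethyl)-2-(methoxymethoxy)phenol
Conditions: NaBH4, MeOH, 0 °C
Reagents that add atoms: none
Why: Borohydride reduction of the aryl aldehyde to the benzylic alcohol, which leaves the aryl bromide, the acetal and the phenol alone.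

Step 4
Reactants: 4 3-bromo-5-(hydroxymethyl)-2-(methoxymethoxy)phenol
Product: 5 aryl bromide Ar–Br
Conditions: TIPSCl (2.5 equiv), imidazole, DMAP (cat.), DMF, rt
Reagents that add atoms: chlorotriisopropylsilane, CC(C)[Si](Cl)(C(C)C)C(C)C
Why: Imidazole-promoted silylation of both the remaining phenol and the primary alcohol as TIPS ethers, which survive base, hydride and heat and later fall together to fluoride.

Step 5
Reactants: 5 aryl bromide Ar–Br
Product: 8 benzylic alcohol Ar–CH2OH, via aryllithium 6 (not isolated), via aldehyde 7 (not isolated)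
Conditions: n-BuLi, THF, −78 °C; DMF, −78 → 0 °C; then MeOH, NaBH4, 0 °C
Reagents that add atoms: N,N-dimethylformamide, CN(C)C=O
Why: Bromine–lithium exchange gives an aryllithium held by the ortho MOM oxygen and not ortho to a silyloxy group (so no retro-Brook shift), and Bouveault formylation followed by borohydride reduction in the same flask delivers the one-carbon benzylic alcohol.

Step 6
Reactants: 8 benzylic alcohol Ar–CH2OH
Product: 9 benzylic bromide Ar–CH2Br
Conditions: CBr4, PPh3, 2,6-lutidine, CH2Cl2, 0 °C (used at once)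
Reagents that add atoms: carbon tetrabromide, BrC(Br)(Br)Br
Why: Appel bromination of the benzylic alcohol under buffered, non-acidic conditions that spare the MOM and TIPS groups.

Step 7
Reactants: 10 (R)-4-methyloxolan-2-one
Product: 12 (3R,4R)-3,4-dimethyloxolan-2-one, via lithium enolate 11 (not isolated)
Conditions: LiN(iPr)2, THF, −78 °C; MeI, −78 → −40 °C
Reagents that add atoms: iodomethane, CI
Why: Lactone enolate alkylation in which iodomethane enters anti to the C4 methyl to give the trans product; this centre is re-enolised in step 8, so its purity is not critical.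

Step 8
Reactants: 12 (3R,4R)-3,4-dimethyloxolan-2-one; 9 benzylic bromide Ar–CH2Br
Product: 14 (3R,4R)-3-(ArCH2)-3,4-dimethyloxolan-2-one, via lithium enolate 13 (not isolated)
Conditions: LiN(iPr)2, THF, −78 °C; 9, DMPU, −78 → −30 °C
Reagents that add atoms: none
Why: Second lactone enolate alkylation creates the quaternary C9, the reactive benzylic bromide attacking the planar enolate anti to the neighbouring C8 methyl so that the arylmethyl group ends trans and the C9 methyl cis to it, as in the target.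

Step 9
Reactants: 14 (3R,4R)-3-(ArCH2)-3,4-dimethyloxolan-2-one
Product: 15 (2R,3R)-2-(ArCH2)-2,3-dimethylbutane-1,4-diol
Conditions: LiAlH4, THF, 0 °C
Reagents that add atoms: none
Why: Hydride reduction of the lactone to the 1,4-diol, with the ethers and both stereocentres unaffected.

Step 10
Reactants: 15 (2R,3R)-2-(ArCH2)-2,3-dimethylbutane-1,4-diol
Product: 16 (3R,4R)-4-(ArCH2)-3,4-dimethyloxolan-2-one
Conditions: TEMPO (cat.), PhI(OAc)2, CH2Cl2, rt
Reagents that add atoms: none
Why: Oxoammonium (TEMPO) oxidative lactonisation, sterically selective for the C7 carbinol over the neopentyl C10 carbinol, so the hydroxy aldehyde closes to the lactol and is oxidised on to the lactone with its carbonyl now at C7.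

Step 11
Reactants: 16 (3R,4R)-4-(ArCH2)-3,4-dimethyloxolan-2-one
Product: 17 (3R,4R)-4-(ArCH2)-3,4-dimethyloxolan-2-ol (anomer mixture)
Conditions: iBu2AlH, CH2Cl2, −78 °C
Reagents that add atoms: none
Why: Partial hydride reduction of the lactone, the tetrahedral aluminium alkoxide being stable at low temperature and giving the lactol on work-up.

Step 12
Reactants: 17 (3R,4R)-4-(ArCH2)-3,4-dimethyloxolan-2-ol
Product: 18 (2R,3S)-2-(ArCH2)-2,3-dimethylpent-4-en-1-ol
Conditions: Ph3PCH3Br, KOtBu, THF, 0 °C → rt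
Reagents that add atoms: methyltriphenylphosphonium bromide, C[P+](c1ccccc1)(c1ccccc1)c1ccccc1.[Br-]
Why: Wittig methylenation of the lactol through its open hydroxy aldehyde gives the C7=C6 vinyl group and frees the C10 alcohol, the unstabilised ylide adding faster than it can enolise C8.

Step 13
Reactants: 19 but-2-yn-1-ol
Product: 21 (2Z)-2-ethenyl-3-iodobut-2-en-1-ol, via magnesium chelate 20 (not isolated)
Conditions: CH2=CHMgCl (3.5 equiv), THF/toluene, reflux; then I2, −78 → 0 °C
Reagents that add atoms: vinylmagnesium chloride, C=C[Mg]Cl; iodine, II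
Why: Hydroxyl-directed anti-carbomagnesiation of a propargylic alcohol puts vinyl on the alkyne carbon next to the carbinol and magnesium on the methyl-bearing carbon in a five-membered alkoxide chelate, and iodinolysis with retention leaves iodine cis to CH2OH and the methyl cis to the vinyl group.

Step 14
Reactants: 21 (2Z)-2-ethenyl-3-iodobut-2-en-1-ol
Product: 22 {[(2Z)-2-ethenyl-3-iodobut-2-en-1-yl]oxy}triethylsilane
Conditions: Et3SiCl, imidazole, CH2Cl2, 0 °C
Reagents that add atoms: chlorotriethylsilane, CC[Si](Cl)(CC)CC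
Why: Silylation of the primary allylic alcohol as a TES ether, chosen because it can later be removed by mild acid without touching TIPS or aryl MOM groups.

Step 15
Reactants: 18 (2R,3S)-2-(ArCH2)-2,3-dimethylpent-4-en-1-ol; 22 {[(2Z)-2-ethenyl-3-iodobut-2-en-1-yl]oxy}triethylsilane
Product: 24 (2R,3S,6Z)-2-(ArCH2)-2,3,6-trimethyl-7-[(triethylsilyloxy)methyl]nona-6,8-dien-1-ol, via alkylborane 23 (not isolated)
Conditions: 9-BBN-H (2.4 equiv), THF, rt → 50 °C; then 22, PdCl2(dppf), AsPh3, Cs2CO3, DMF/H2O, rt → 45 °C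
Reagents that add atoms: none
Why: Anti-Markovnikov hydroboration of the only alkene followed by B-alkyl Suzuki–Miyaura coupling, which proceeds with retention at the alkenyl iodide and so forms C5–C6 with C6 cis to the CH2O group (outside on the diene).

Step 16
Reactants: 24 (2R,3S,6Z)-2-(ArCH2)-2,3,6-trimethyl-7-[(triethylsilyloxy)methyl]nona-6,8-dien-1-ol
Product: 25 (2R,3S,6Z)-2-(ArCH2)-2,3,6-trimethyl-7-[(triethylsilyloxy)methyl]nona-6,8-dienal
Conditions: Dess–Martin periodinane, NaHCO3, CH2Cl2, 0 °C → rt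
Reagents that add atoms: none
Why: Dess–Martin oxidation of the neopentyl alcohol to an aldehyde that has no α-hydrogen and therefore cannot epimerise, under buffered conditions that leave the diene and silyl ethers intact.

Step 17
Reactants: 25 (2R,3S,6Z)-2-(ArCH2)-2,3,6-trimethyl-7-[(triethylsilyloxy)methyl]nona-6,8-dienal; 26 diethyl [(phenylsulfonyl)methyl]phosphonate
Product: 28 {[(1E,3R,4S,7Z)-3-(ArCH2)-3,4,7-trimethyl-8-[(triethylsilyloxy)methyl]deca-1,7,9-trien-1-yl]sulfonyl}benzene, via phosphonate carbanion 27 (not isolated)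
Conditions: NaH, THF, 0 °C; then 25, 0 °C → rt
Reagents that add atoms: none
Why: Horner–Wadsworth–Emmons olefination with a sulfonyl-stabilised phosphonate carbanion, which should give the (E)-vinyl sulfone and supplies C1.

Step 18
Reactants: 28 (E)-vinyl sulfone triene
Product: 29 triethyl{[(4S,4aS,5R,6S,8aS)-5-(ArCH2)-5,6,8a-trimethyl-4-(phenylsulfonyl)-3,4,4a,5,6,7,8,8a-octahydronaphthalen-1-yl]methoxy}silane
Conditions: PhMe (0.01 M, degassed), BHT, sealed tube, 190 °C
Reagents that add atoms: none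
Why: Thermal intramolecular Diels–Alder reaction: the LUMO-lowered (E)-vinyl sulfone C1=C10 adds suprafacially in one concerted [4+2] step to the tethered diene C2=C3–C4=C5, forming C1–C2 and C5–C10, the known behaviour of 1-sulfonyl-1,7,9-decatrienes. Ring A closes as the new cyclohexene of the [4+2] (C3=C4 remains), and ring B closes as the six-membered ring spanned by the four-atom tether C6–C9 between diene terminus C5 and dienophile carbon C10. C5 and C10 are fixed relative to each other by the diene geometry (C6 outside, methyl inside) and the anti placement of the tether, which puts H-10 trans to the C5 methyl; C1 follows from the (E)-dienophile, the sulfone ending endo and trans to C9, and is erased in step 19. Relative to the preset C8 and C9, the diene face is chosen by a chair-like tether in which the C8 methyl and the arylmethyl group on C9 are equatorial and only the C9 methyl is axial. The step needs tether-anti over tether-syn closure and cycloaddition faster than [1,5]-hydrogen shift of the inside methyl. The geminal substitution at C9 next to the dienophile should help the closure, and high dilution with a radical inhibitor suppresses intermolecular and radical pathways.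

Step 19
Reactants: 29 sulfonyl octalin
Product: 30 triethyl{[(4aS,5R,6S,8aS)-5-(ArCH2)-5,6,8a-trimethyl-3,4,4a,5,6,7,8,8a-octahydronaphthalen-1-yl]methoxy}silane
Conditions: 6% Na(Hg), Na2HPO4, MeOH/THF, −20 °C
Reagents that add atoms: none
Why: Reductive desulfonylation by electron transfer cleaves the C1–S bond and protonates C1, while the buffer protects the silyl ethers and the isolated trisubstituted alkene is not reduced.

Step 20
Reactants: 30 desulfonylated octalin
Product: 31 [(4aS,5R,6S,8aS)-5-(ArCH2)-5,6,8a-trimethyl-3,4,4a,5,6,7,8,8a-octahydronaphthalen-1-yl]methanol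
Conditions: PPTS, MeOH/CH2Cl2, 0 °C
Reagents that add atoms: none
Why: Acid-catalysed methanolysis of the primary TES ether, which is orders of magnitude more labile than the TIPS ethers and the aryl MOM ether.

Step 21
Reactants: 31 allylic alcohol
Product: 34 (1R,2S,4aS,8aS)-1-(ArCH2)-1,2,4a-trimethyl-5-methylidenedecahydronaphthalene, via sulfonylhydrazine 32 (not isolated), via allylic diazene 33 (not isolated)
Conditions: PPh3, DEAD, 2-nitrobenzenesulfonylhydrazide, N-methylmorpholine, −30 °C → rt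
Reagents that add atoms: none
Why: Reductive 1,3-transposition of an allylic alcohol: Mitsunobu N-alkylation at C11, loss of sulfinic acid to the monoalkyl diazene and retro-ene loss of N2 deliver hydrogen to C3 and leave C4=C11, with no stereocentre created.

Step 22
Reactants: 34 protected exocyclic alkene
Product: 36 2-{[(1R,2S,4aS,8aS)-1,2,4a-trimethyl-5-methylidenedecahydronaphthalen-1-yl]methyl}-6-(triisopropylsilyloxy)-4-[(triisopropylsilyloxy)methyl]phenol, via aryl trimethylsilyl ether 35 (not isolated)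
Conditions: TMSOTf, 2,2′-bipyridyl, CH2Cl2, 0 °C → rt; then H2O
Reagents that add atoms: none
Why: Bipyridyl-buffered silyl triflate cleavage of an aromatic MOM ether through the aryl TMS ether, hydrolysed on work-up; the near-neutral medium should spare the 1,1-disubstituted alkene, the para benzylic silyl ether and the aryl TIPS ether.

Step 23
Reactants: 36 phenol
Product: 37 sodium 2-{[(1R,2S,4aS,8aS)-1,2,4a-trimethyl-5-methylidenedecahydronaphthalen-1-yl]methyl}-6-(triisopropylsilyloxy)-4-[(triisopropylsilyloxy)methyl]phenyl sulfate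
Conditions: SO3·pyridine, pyridine, 50 °C; then aq NaHCO3
Reagents that add atoms: sulfur trioxide–pyridine complex, O=S(=O)([O-])[n+]1ccccc1; sodium hydrogencarbonate, [Na+].OC(=O)[O-]
Why: O-sulfation of the only free hydroxyl with an amine–SO3 complex, so the site of the sulfate is fixed by the protecting-group pattern and not by selectivity.

Step 24
Reactants: 37 sodium aryl sulfate
Product: 38 2-{[(1R,2S,4aS,8aS)-1,2,4a-trimethyl-5-methylidenedecahydronaphthalen-1-yl]methyl}-6-hydroxy-4-(hydroxymethyl)phenyl hydrogen sulfate (CNP0353860.3)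
Conditions: HF·pyridine, pyridine, THF, 0 °C → rt; then sulfonic acid resin (H+ form), MeOH, 0 °C
Reagents that add atoms: none
Why: Fluoride-driven cleavage of both TIPS ethers through Si–F bond formation in a buffered medium to which the aryl sulfate monoester and the exocyclic alkene should be stable, with protonation of the sulfate to the form drawn.

**Compound list**

1 | 5-bromovanillin (3-bromo-4-hydroxy-5-methoxybenzaldehyde) | COc1cc(C=O)cc(Br)c1O | starting material
2 | 3-bromo-4,5-dihydroxybenzaldehyde | O=Cc1cc(O)c(O)c(Br)c1 | intermediate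
3 | 3-bromo-5-hydroxy-4-(methoxymethoxy)benzaldehyde | COCOc1c(O)cc(C=O)cc1Br | intermediate
4 | 3-bromo-5-(hydroxymethyl)-2-(methoxymethoxy)phenol | COCOc1c(O)cc(CO)cc1Br | intermediate
5 | {[3-bromo-4-(methoxymethoxy)-5-(triisopropylsilyloxy)benzyl]oxy}triisopropylsilane (Ar–Br) | COCOc1c(Br)cc(CO[Si](C(C)C)(C(C)C)C(C)C)cc1O[Si](C(C)C)(C(C)C)C(C)C | intermediate
6 | aryllithium Ar–Li | COCOc1c([Li])cc(CO[Si](C(C)C)(C(C)C)C(C)C)cc1O[Si](C(C)C)(C(C)C)C(C)C | intermediate
7 | aldehyde Ar–CHO | COCOc1c(C=O)cc(CO[Si](C(C)C)(C(C)C)C(C)C)cc1O[Si](C(C)C)(C(C)C)C(C)C | intermediate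
8 | benzylic alcohol Ar–CH2OH | COCOc1c(CO)cc(CO[Si](C(C)C)(C(C)C)C(C)C)cc1O[Si](C(C)C)(C(C)C)C(C)C | intermediate
9 | benzylic bromide Ar–CH2Br | COCOc1c(CBr)cc(CO[Si](C(C)C)(C(C)C)C(C)C)cc1O[Si](C(C)C)(C(C)C)C(C)C | intermediate
10 | (R)-4-methyloxolan-2-one | O=C1C[C@@H](C)CO1 | starting material
11 | lithium enolate of 10 | [Li]OC1=C[C@@H](C)CO1 | intermediate
12 | (3R,4R)-3,4-dimethyloxolan-2-one | O=C1[C@H](C)[C@@H](C)CO1 | intermediate
13 | lithium enolate of 12 | [Li]OC1=C(C)[C@@H](C)CO1 | intermediate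
14 | (3R,4R)-3-(ArCH2)-3,4-dimethyloxolan-2-one | O=C1[C@](C)(Cc2cc(CO[Si](C(C)C)(C(C)C)C(C)C)cc(O[Si](C(C)C)(C(C)C)C(C)C)c2OCOC)[C@@H](C)CO1 | intermediate
15 | (2R,3R)-2-(ArCH2)-2,3-dimethylbutane-1,4-diol | OC[C@](C)(Cc1cc(CO[Si](C(C)C)(C(C)C)C(C)C)cc(O[Si](C(C)C)(C(C)C)C(C)C)c1OCOC)[C@@H](C)CO | intermediate
16 | (3R,4R)-4-(ArCH2)-3,4-dimethyloxolan-2-one | O=C1[C@H](C)[C@@](C)(Cc2cc(CO[Si](C(C)C)(C(C)C)C(C)C)cc(O[Si](C(C)C)(C(C)C)C(C)C)c2OCOC)CO1 | intermediate
17 | (3R,4R)-4-(ArCH2)-3,4-dimethyloxolan-2-ol (anomer mixture) | OC1[C@H](C)[C@@](C)(Cc2cc(CO[Si](C(C)C)(C(C)C)C(C)C)cc(O[Si](C(C)C)(C(C)C)C(C)C)c2OCOC)CO1 | intermediate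
18 | (2R,3S)-2-(ArCH2)-2,3-dimethylpent-4-en-1-ol | OC[C@](C)(Cc1cc(CO[Si](C(C)C)(C(C)C)C(C)C)cc(O[Si](C(C)C)(C(C)C)C(C)C)c1OCOC)[C@@H](C)C=C | intermediate
19 | but-2-yn-1-ol | CC#CCO | starting material
20 | magnesium chelate (4-ethenyl-3-methyl-2,5-dihydro-1,2-oxamagnesole) | C=CC1=C(C)[Mg]OC1 | intermediate
21 | (2Z)-2-ethenyl-3-iodobut-2-en-1-ol | I/C(C)=C(\CO)C=C | intermediate
22 | {[(2Z)-2-ethenyl-3-iodobut-2-en-1-yl]oxy}triethylsilane | I/C(C)=C(\CO[Si](CC)(CC)CC)C=C | intermediate
23 | B-alkyl-9-BBN from 18 (C6–B; hydroxyl held as its 9-BBN borinate) | C1CCC2CCCC1B2OC[C@](C)(Cc1cc(CO[Si](C(C)C)(C(C)C)C(C)C)cc(O[Si](C(C)C)(C(C)C)C(C)C)c1OCOC)[C@@H](C)CCB1C2CCCC1CCC2 | intermediate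
24 | (2R,3S,6Z)-2-(ArCH2)-2,3,6-trimethyl-7-[(triethylsilyloxy)methyl]nona-6,8-dien-1-ol | OC[C@](C)(Cc1cc(CO[Si](C(C)C)(C(C)C)C(C)C)cc(O[Si](C(C)C)(C(C)C)C(C)C)c1OCOC)[C@@H](C)CC/C(C)=C(\CO[Si](CC)(CC)CC)C=C | intermediate
25 | (2R,3S,6Z)-2-(ArCH2)-2,3,6-trimethyl-7-[(triethylsilyloxy)methyl]nona-6,8-dienal | O=C[C@](C)(Cc1cc(CO[Si](C(C)C)(C(C)C)C(C)C)cc(O[Si](C(C)C)(C(C)C)C(C)C)c1OCOC)[C@@H](C)CC/C(C)=C(\CO[Si](CC)(CC)CC)C=C | intermediate
26 | diethyl [(phenylsulfonyl)methyl]phosphonate | CCOP(=O)(CS(=O)(=O)c1ccccc1)OCC | starting material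
27 | sodium carbanion of 26 | [Na+].CCOP(=O)([CH-]S(=O)(=O)c1ccccc1)OCC | intermediate
28 | {[(1E,3R,4S,7Z)-3-(ArCH2)-3,4,7-trimethyl-8-[(triethylsilyloxy)methyl]deca-1,7,9-trien-1-yl]sulfonyl}benzene | O=S(=O)(c1ccccc1)/C=C/[C@](C)(Cc1cc(CO[Si](C(C)C)(C(C)C)C(C)C)cc(O[Si](C(C)C)(C(C)C)C(C)C)c1OCOC)[C@@H](C)CC/C(C)=C(\CO[Si](CC)(CC)CC)C=C | intermediate
29 | triethyl{[(4S,4aS,5R,6S,8aS)-5-(ArCH2)-5,6,8a-trimethyl-4-(phenylsulfonyl)-3,4,4a,5,6,7,8,8a-octahydronaphthalen-1-yl]methoxy}silane (decalin numbering 1S,5S,8S,9R,10S) | CC[Si](CC)(CC)OCC1=CC[C@H](S(=O)(=O)c2ccccc2)[C@H]2[C@](C)(Cc3cc(CO[Si](C(C)C)(C(C)C)C(C)C)cc(O[Si](C(C)C)(C(C)C)C(C)C)c3OCOC)[C@@H](C)CC[C@]12C | intermediate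
30 | triethyl{[(4aS,5R,6S,8aS)-5-(ArCH2)-5,6,8a-trimethyl-3,4,4a,5,6,7,8,8a-octahydronaphthalen-1-yl]methoxy}silane | CC[Si](CC)(CC)OCC1=CCC[C@H]2[C@](C)(Cc3cc(CO[Si](C(C)C)(C(C)C)C(C)C)cc(O[Si](C(C)C)(C(C)C)C(C)C)c3OCOC)[C@@H](C)CC[C@]12C | intermediate
31 | [(4aS,5R,6S,8aS)-5-(ArCH2)-5,6,8a-trimethyl-3,4,4a,5,6,7,8,8a-octahydronaphthalen-1-yl]methanol | OCC1=CCC[C@H]2[C@](C)(Cc3cc(CO[Si](C(C)C)(C(C)C)C(C)C)cc(O[Si](C(C)C)(C(C)C)C(C)C)c3OCOC)[C@@H](C)CC[C@]12C | intermediate
32 | N-(C11-alkyl)-N-(2-nitrophenylsulfonyl)hydrazine of 31 | NN(CC1=CCC[C@H]2[C@](C)(Cc3cc(CO[Si](C(C)C)(C(C)C)C(C)C)cc(O[Si](C(C)C)(C(C)C)C(C)C)c3OCOC)[C@@H](C)CC[C@]12C)S(=O)(=O)c1ccccc1[N+](=O)[O-] | intermediate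
33 | allylic diazene (C11–N=NH) | N=NCC1=CCC[C@H]2[C@](C)(Cc3cc(CO[Si](C(C)C)(C(C)C)C(C)C)cc(O[Si](C(C)C)(C(C)C)C(C)C)c3OCOC)[C@@H](C)CC[C@]12C | intermediate
34 | (1R,2S,4aS,8aS)-1-(ArCH2)-1,2,4a-trimethyl-5-methylidenedecahydronaphthalene | C=C1CCC[C@H]2[C@](C)(Cc3cc(CO[Si](C(C)C)(C(C)C)C(C)C)cc(O[Si](C(C)C)(C(C)C)C(C)C)c3OCOC)[C@@H](C)CC[C@]12C | intermediate
35 | aryl trimethylsilyl ether of 36 | C=C1CCC[C@H]2[C@](C)(Cc3cc(CO[Si](C(C)C)(C(C)C)C(C)C)cc(O[Si](C(C)C)(C(C)C)C(C)C)c3O[Si](C)(C)C)[C@@H](C)CC[C@]12C | intermediate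
36 | 2-{[(1R,2S,4aS,8aS)-1,2,4a-trimethyl-5-methylidenedecahydronaphthalen-1-yl]methyl}-6-(triisopropylsilyloxy)-4-[(triisopropylsilyloxy)methyl]phenol | C=C1CCC[C@H]2[C@](C)(Cc3cc(CO[Si](C(C)C)(C(C)C)C(C)C)cc(O[Si](C(C)C)(C(C)C)C(C)C)c3O)[C@@H](C)CC[C@]12C | intermediate
37 | sodium sulfate of 36 | C=C1CCC[C@H]2[C@](C)(Cc3cc(CO[Si](C(C)C)(C(C)C)C(C)C)cc(O[Si](C(C)C)(C(C)C)C(C)C)c3OS(=O)(=O)[O-])[C@@H](C)CC[C@]12C.[Na+] | intermediate
38 | 2-{[(1R,2S,4aS,8aS)-1,2,4a-trimethyl-5-methylidenedecahydronaphthalen-1-yl]methyl}-6-hydroxy-4-(hydroxymethyl)phenyl hydrogen sulfate | C=C1CCC[C@H]2[C@](C)(Cc3cc(CO)cc(O)c3OS(=O)(=O)O)[C@@H](C)CC[C@]12C | target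

**Step count**

Total: 24 steps. Longest linear sequence: 21 steps (steps 1–6, 8–12, 15–24, from 5-bromovanillin).

**Steps most likely to fail**

1. Step 18. The cycloaddition at the fully substituted diene terminus may be slower than [1,5]-hydrogen shift of the inside methyl at 190 °C, or may close tether-syn or on the other diene face. The fallback sets out from aldehyde 25 and comes back at 30. A Henry reaction with nitromethane (KOtBu cat.) would give the β-nitro alcohol F1. MsCl/Et3N would convert it through the mesylate F2 into the (E)-nitroalkene F3. This much stronger dienophile should cyclise in toluene at 80–110 °C, below the range where the hydrogen shift competes, through the same tether-anti arrangement to the nitro octalin F4. Radical denitration (Bu3SnH, AIBN, toluene, reflux) would then replace the C1 nitro group by hydrogen and give 30.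

2. Step 15. Transmetalation and reductive elimination at the tetrasubstituted alkenyl iodide may be slow, so that protodeboronation or β-hydride elimination of the branched alkylborane takes over. The fallback sets out from alkenol 18 and comes back at 24. Hydroboration–oxidation (9-BBN-H; NaOH, H2O2) would give the 1,5-diol F5. Appel iodination (I2, PPh3, imidazole), selective for the unhindered C6 carbinol over the neopentyl one, would give the iodo alcohol F6, and pivaloylation (PivCl, pyridine, DMAP) the iodo pivalate F7. Zinc insertion (Zn, LiCl, THF) would give the alkylzinc iodide F8, and Negishi coupling with 22 (Pd(PtBu3)2, THF) the coupled pivalate F9. Cleavage of the pivalate with iBu2AlH at −78 °C would then give 24.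

3. Step 21. Mitsunobu displacement at the C11 carbinol beside the quaternary C5 may be too slow at −30 °C, so the sulfonylhydrazide decomposes before it is alkylated. The fallback sets out from 31 and comes back at 34. ClCO2Me/pyridine would give the methyl carbonate F10. Pd(OAc)2/PBu3 with ammonium formate in THF would then ionise it to the π-allyl palladium formate, which loses CO2 and delivers hydride to the more substituted allyl terminus C3, leaving the exocyclic C4=C11 alkene of 34.

**Further compounds**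

F1 | step 18 | β-nitro alcohol from 25 (C10 carbinol, epimer mixture) | O=[N+]([O-])CC(O)[C@](C)(Cc1cc(CO[Si](C(C)C)(C(C)C)C(C)C)cc(O[Si](C(C)C)(C(C)C)C(C)C)c1OCOC)[C@@H](C)CC/C(C)=C(\CO[Si](CC)(CC)CC)C=C
F2 | step 18 | mesylate of F1 | O=[N+]([O-])CC(OS(C)(=O)=O)[C@](C)(Cc1cc(CO[Si](C(C)C)(C(C)C)C(C)C)cc(O[Si](C(C)C)(C(C)C)C(C)C)c1OCOC)[C@@H](C)CC/C(C)=C(\CO[Si](CC)(CC)CC)C=C
F3 | step 18 | (E)-nitroalkene triene (nitro in place of the sulfone of 28) | O=[N+]([O-])/C=C/[C@](C)(Cc1cc(CO[Si](C(C)C)(C(C)C)C(C)C)cc(O[Si](C(C)C)(C(C)C)C(C)C)c1OCOC)[C@@H](C)CC/C(C)=C(\CO[Si](CC)(CC)CC)C=C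
F4 | step 18 | nitro octalin (C1 nitro analogue of 29) | CC[Si](CC)(CC)OCC1=CC[C@H]([N+](=O)[O-])[C@H]2[C@](C)(Cc3cc(CO[Si](C(C)C)(C(C)C)C(C)C)cc(O[Si](C(C)C)(C(C)C)C(C)C)c3OCOC)[C@@H](C)CC[C@]12C
F5 | step 15 | (2R,3S)-2-(ArCH2)-2,3-dimethylpentane-1,5-diol | OC[C@](C)(Cc1cc(CO[Si](C(C)C)(C(C)C)C(C)C)cc(O[Si](C(C)C)(C(C)C)C(C)C)c1OCOC)[C@@H](C)CCO
F6 | step 15 | (2R,3S)-2-(ArCH2)-5-iodo-2,3-dimethylpentan-1-ol | OC[C@](C)(Cc1cc(CO[Si](C(C)C)(C(C)C)C(C)C)cc(O[Si](C(C)C)(C(C)C)C(C)C)c1OCOC)[C@@H](C)CCI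
F7 | step 15 | pivalate of F6 | CC(C)(C)C(=O)OC[C@](C)(Cc1cc(CO[Si](C(C)C)(C(C)C)C(C)C)cc(O[Si](C(C)C)(C(C)C)C(C)C)c1OCOC)[C@@H](C)CCI
F8 | step 15 | alkylzinc iodide from F7 | CC(C)(C)C(=O)OC[C@](C)(Cc1cc(CO[Si](C(C)C)(C(C)C)C(C)C)cc(O[Si](C(C)C)(C(C)C)C(C)C)c1OCOC)[C@@H](C)CC[Zn]I
F9 | step 15 | pivalate of 24 | CC(C)(C)C(=O)OC[C@](C)(Cc1cc(CO[Si](C(C)C)(C(C)C)C(C)C)cc(O[Si](C(C)C)(C(C)C)C(C)C)c1OCOC)[C@@H](C)CC/C(C)=C(\CO[Si](CC)(CC)CC)C=C
F10 | step 21 | methyl carbonate of 31 | COC(=O)OCC1=CCC[C@H]2[C@](C)(Cc3cc(CO[Si](C(C)C)(C(C)C)C(C)C)cc(O[Si](C(C)C)(C(C)C)C(C)C)c3OCOC)[C@@H](C)CC[C@]12C
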